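**Retrosynthetic overview** (chromene numbering; ring A = anisyl ring, ring B = arene of the chromene, ring C = pyran)
- Side-chain arm, no ring formed: the two carbonyl carbons and the future C6–C7 of ring B come from arylglyoxal hydrate 1 (dried to aldehyde 2) and HC≡CMgBr 3, by way of acyloin 4 and its oxidation to ynedione 5.
- Ring C is cut at C4–C4a and O1–C2: keto ester 6 and prenal 7 (Knoevenagel to oxatriene 8, oxa-6π closure to 2H-pyran 9).
- Ring B is cut at C5–C6 and C7–C8: 9, as dienolate 10 and silyl ketene acetal diene 11, reacts with 5 in a Diels–Alder reaction to 12, which loses MeOH and Me3SiOH to give dielsianone 13.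
- Order of ring formation: ring A is bought; ring C, then ring B, both in one flask in step 3 (the arene is grown on the pyran).

Assumption: the target has no stereocentre, so "single enantiomer" is read as the one achiral compound drawn.

**Step 1**
Reactants: 1 2,2-dihydroxy-1-(4-methoxyphenyl)ethan-1-one (4-methoxyphenylglyoxal monohydrate); 3 ethynylmagnesium bromide (HC≡CMgBr, 0.5 M in THF)
Product: 4 rac-2-hydroxy-1-(4-methoxyphenyl)but-3-yn-1-one, via anhydrous 4-methoxyphenylglyoxal 2 (not isolated)
Conditions: PhMe, reflux, Dean–Stark; then HC≡CMgBr (1.05 equiv), THF, −78 °C, 1 h; 1 M HCl, 0 °C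
Reagents that add atoms: none
Why: Chemoselective Grignard 1,2-addition, because the aldehyde carbonyl of anhydrous 2 is much more electrophilic than the para-methoxy-deactivated aryl ketone, so one equivalent at −78 °C gives the acyloin, whose new stereocentre forms racemic and is erased in step 2.

**Step 2**
Reactants: 4 rac-2-hydroxy-1-(4-methoxyphenyl)but-3-yn-1-one
Product: 5 1-(4-methoxyphenyl)but-3-yne-1,2-dione
Conditions: Dess–Martin periodinane (1.2 equiv), CH2Cl2, 0 °C → rt, 1 h; pentane/Et2O, filtration through SiO2; used at once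
Reagents that add atoms: none
Why: Dess–Martin oxidation of a secondary α-hydroxy ketone to the 1,2-diketone runs under neutral, anhydrous, non-nucleophilic conditions that spare the terminal alkyne and avoid hydration of or conjugate addition to the electrophilic ynedione; no stereocentre remains.

**Step 3**
Reactants: 6 methyl 4-methoxy-3-oxobutanoate; 7 3-methylbut-2-enal (prenal); 5 1-(4-methoxyphenyl)but-3-yne-1,2-dione
Product: 13 dielsianone, via oxatriene 8 (not isolated), via 2H-pyran ester 9 (not isolated), via lithium dienolate 10 (not isolated), via silyl ketene acetal diene 11 (not isolated), via Diels–Alder cycloadduct 12 (not isolated)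
Conditions: 6, 7 (1.0 equiv), piperidine, AcOH (5 mol % each), MgSO4, THF, rt, 16 h; cannula-filtered into LiN(iPr)2 (1.2 equiv), THF, −78 °C, then Me3SiCl (1.5 equiv), −78 → 0 °C; volatiles off, PhMe; 5 (0.85 equiv), −20 °C → rt; 1 M HCl/THF, 0 °C
Reagents that add atoms: none
Why: Proposed new method: Knoevenagel condensation and oxa-6π electrocyclisation close ring C (oxatriene 8 collapses to 2H-pyran 9, favoured by the gem-dimethyl group and the 5-ester), γ-deprotonation and O-silylation then give the cis-locked exocyclic 1-alkoxy-1-silyloxy diene 11, whose MeO-bearing CH terminus bonds to the unsubstituted alkyne carbon of 5 in a Diels–Alder reaction so that the ketene-acetal carbon ends next to the acyl group, and acid work-up expels MeOH and Me3SiOH to aromatise ring B with 5-OH, 6-acyl, 7-H and 8-OMe in place; the closest known reaction types are the amine-catalysed formal [3+3] synthesis of 2H-pyrans from β-keto esters and enals and the Diels–Alder benzannulation of Brassard-type dienes with alkynones, and no stereocentre survives.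

**Compound list**
1 | 2,2-dihydroxy-1-(4-methoxyphenyl)ethan-1-one (4-methoxyphenylglyoxal monohydrate) | COc1ccc(cc1)C(=O)C(O)O | starting material
2 | 2-(4-methoxyphenyl)-2-oxoacetaldehyde (anhydrous 4-methoxyphenylglyoxal) | COc1ccc(cc1)C(=O)C=O | intermediate
3 | ethynylmagnesium bromide | C#C[Mg]Br | starting material
4 | rac-2-hydroxy-1-(4-methoxyphenyl)but-3-yn-1-one (racemate) | COc1ccc(cc1)C(=O)C(O)C#C | intermediate
5 | 1-(4-methoxyphenyl)but-3-yne-1,2-dione | COc1ccc(cc1)C(=O)C(=O)C#C | intermediate
6 | methyl 4-methoxy-3-oxobutanoate | COCC(=O)CC(=O)OC | starting material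
7 | 3-methylbut-2-enal | CC(C)=CC=O | starting material
8 | methyl (2E)-2-(methoxyacetyl)-5-methylhexa-2,4-dienoate | COCC(=O)/C(C(=O)OC)=C\C=C(C)C | intermediate
9 | methyl 6-(methoxymethyl)-2,2-dimethyl-2H-pyran-5-carboxylate | COCC1=C(C(=O)OC)C=CC(C)(C)O1 | intermediate
10 | lithium [(6Z)-6-(methoxymethylidene)-2,2-dimethyl-2H-pyran-5(6H)-ylidene](methoxy)methanolate | CO/C=C1\OC(C)(C)C=CC1=C([O-])OC.[Li+] | intermediate
11 | (6Z)-5-[methoxy(trimethylsilyloxy)methylidene]-6-(methoxymethylidene)-2,2-dimethyl-5,6-dihydro-2H-pyran (ketene acetal geometry not controlled) | CO/C=C1\OC(C)(C)C=CC1=C(OC)O[Si](C)(C)C | intermediate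
12 | 1-[5,8-dimethoxy-2,2-dimethyl-5-(trimethylsilyloxy)-5,8-dihydro-2H-chromen-6-yl]-2-(4-methoxyphenyl)ethane-1,2-dione (racemic diastereomer mixture; both stereocentres lost on aromatisation) | COC1C=C(C(=O)C(=O)c2ccc(OC)cc2)C(OC)(O[Si](C)(C)C)C2=C1OC(C)(C)C=C2 | intermediate
13 | dielsianone, 1-(5-hydroxy-8-methoxy-2,2-dimethyl-2H-chromen-6-yl)-2-(4-methoxyphenyl)ethane-1,2-dione (achiral) | COc1ccc(C(=O)C(=O)c2cc(OC)c3c(c2O)C=CC(C)(C)O3)cc1 | target

**Step count and risk**
Total steps: 3. Longest linear sequence: 3 (1 → 4 → 5 → 13); 6 and 7 enter in step 3.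

Most at risk is step 3. The water and amine left from the condensation can spoil the lithium amide stage, diene 11 is moisture-sensitive, and the 1,2-dione of 5 may be attacked by the silyl ketene acetal (aldol or hetero-Diels–Alder) instead of the alkyne. The fallback reverses the ring order and makes the arene first from an acyclic diene. It sets out from 6: Et3N/Me3SiCl gives methyl 4-methoxy-3-(trimethylsilyloxy)but-2-enoate F1, and LiN(iPr)2/Me3SiCl at −78 °C gives 1,4-dimethoxy-1,3-bis(trimethylsilyloxy)buta-1,3-diene F2. F2 and 5 (PhMe, rt) give the cycloadduct 1-[3,6-dimethoxy-4,6-bis(trimethylsilyloxy)cyclohexa-1,4-dien-1-yl]-2-(4-methoxyphenyl)ethane-1,2-dione F3, which dilute HCl aromatises to 1-(2,4-dihydroxy-5-methoxyphenyl)-2-(4-methoxyphenyl)ethane-1,2-dione F4. Condensation of F4 with 7 (Ca(OH)2, MeOH, rt; aldol at the carbon between the two hydroxyls, o-quinone methide, oxa-6π closure through the non-chelated hydroxyl) comes back to the route at 13.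

Second is step 2. The terminal ynedione 5 may be cleaved by the periodinane, or hydrate or polymerise on handling. The fallback brings in the second carbonyl last. It sets out from 3: 4-methoxyphenylacetic acid is converted (CDI, MeNHOMe·HCl) into N-methoxy-2-(4-methoxyphenyl)-N-methylacetamide F5, which with 3 gives 1-(4-methoxyphenyl)but-3-yn-2-one F6. F6 takes the place of 5 in the flask sequence of step 3 and reacts with diene 11 to give the cycloadduct 1-[5,8-dimethoxy-2,2-dimethyl-5-(trimethylsilyloxy)-5,8-dihydro-2H-chromen-6-yl]-2-(4-methoxyphenyl)ethan-1-one F7. Acid work-up gives 1-(5-hydroxy-8-methoxy-2,2-dimethyl-2H-chromen-6-yl)-2-(4-methoxyphenyl)ethan-1-one F8, and Riley oxidation of its benzylic CH2 (SeO2, dioxane/H2O, 90 °C) comes back at 13.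

Third is step 1. The anhydrous glyoxal 2 can oligomerise, and the Grignard reagent can add twice or to the ketone. The fallback makes the C–C bond by acyl substitution instead of carbonyl addition. It sets out from 3: N,N'-dimethoxy-N,N'-dimethyloxamide and 4-MeOC6H4MgBr (1 equiv, THF, −78 °C) give N-methoxy-2-(4-methoxyphenyl)-N-methyl-2-oxoacetamide F9. Addition of 3 to the chelating Weinreb amide carbonyl of F9 (−78 → 0 °C, inverse quench into cold 1 M HCl) comes back to the route directly at 5, with no acyloin and no oxidation.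

**Further compounds**
F1 | step 3 | methyl 4-methoxy-3-(trimethylsilyloxy)but-2-enoate (E/Z mixture) | COCC(O[Si](C)(C)C)=CC(=O)OC
F2 | step 3 | 1,4-dimethoxy-1,3-bis(trimethylsilyloxy)buta-1,3-diene (mixture of geometric isomers) | COC=C(O[Si](C)(C)C)C=C(OC)O[Si](C)(C)C
F3 | step 3 | 1-[3,6-dimethoxy-4,6-bis(trimethylsilyloxy)cyclohexa-1,4-dien-1-yl]-2-(4-methoxyphenyl)ethane-1,2-dione (racemic diastereomer mixture) | COC1C=C(C(=O)C(=O)c2ccc(OC)cc2)C(OC)(O[Si](C)(C)C)C=C1O[Si](C)(C)C
F4 | step 3 | 1-(2,4-dihydroxy-5-methoxyphenyl)-2-(4-methoxyphenyl)ethane-1,2-dione | COc1ccc(cc1)C(=O)C(=O)c1cc(OC)c(O)cc1O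
F5 | step 2 | N-methoxy-2-(4-methoxyphenyl)-N-methylacetamide | COc1ccc(CC(=O)N(C)OC)cc1
F6 | step 2 | 1-(4-methoxyphenyl)but-3-yn-2-one | COc1ccc(CC(=O)C#C)cc1
F7 | step 2 | 1-[5,8-dimethoxy-2,2-dimethyl-5-(trimethylsilyloxy)-5,8-dihydro-2H-chromen-6-yl]-2-(4-methoxyphenyl)ethan-1-one (racemic diastereomer mixture) | COC1C=C(C(=O)Cc2ccc(OC)cc2)C(OC)(O[Si](C)(C)C)C2=C1OC(C)(C)C=C2
F8 | step 2 | 1-(5-hydroxy-8-methoxy-2,2-dimethyl-2H-chromen-6-yl)-2-(4-methoxyphenyl)ethan-1-one | COc1ccc(CC(=O)c2cc(OC)c3c(c2O)C=CC(C)(C)O3)cc1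
F9 | step 1 | N-methoxy-2-(4-methoxyphenyl)-N-methyl-2-oxoacetamide | COc1ccc(cc1)C(=O)C(=O)N(C)OC
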